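The plan avoids making the crowded biaryl bond G-C8–D-C3' by cross-coupling (G = 5,7-dihydroxyisoflavone half, D = 7-hydroxyisoflavone half). Ring B of D is instead grown around an alkyne that already sits on G-C8. The feature exploited is that D-C3', which carries G-C8, and the oxygenated D-C4' are neighbours in ring B. They therefore map onto the two carbons of an aryl ynol ether. Cycloaddition of 8-(ethoxyethynyl)tri-O-methylgenistein with methyl coumalate, followed by loss of CO2, forms D-C2'–C3' and D-C4'–C5' and completes ring B. It also leaves an ester on D-C1', para to oxygen, from which the D chromone is built.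

Key step: step 4

Remark on the chemistry: the target string has no stereodescriptor and no stereocentre. The G-C8–D-C3' axis (three small ortho substituents) is taken as configurationally unspecified, so no atroposelective control is planned.

Step 1
Reactants: 1 genistein
Product: 2 5,7-dimethoxy-3-(4-methoxyphenyl)chromen-4-one (tri-O-methylgenistein)
Conditions: Me2SO4 (excess), K2CO3, acetone, reflux
Reagents that add atoms: dimethyl sulfate COS(=O)(=O)OC
Why: Williamson-type O-methylation of all three phenols; the hard electrophile keeps alkylation on oxygen, and excess reagent with prolonged reflux overcomes the hydrogen bond that ties the 5-OH to the C4 carbonyl.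

Step 2
Reactants: 2 tri-O-methylgenistein
Product: 3 8-iodo-5,7-dimethoxy-3-(4-methoxyphenyl)chromen-4-one
Conditions: NIS (1.05 equiv), CF3CO2H (cat.), MeCN, 0 °C → rt, dark
Reagents that add atoms: N-iodosuccinimide O=C1CCC(=O)N1I
Why: Electrophilic aromatic iodination; ring A, whose three oxygen donors all direct to C6/C8, outcompetes the anisyl ring, and in 5,7-dialkoxychromones attack goes to C8 because C6 is squeezed between two methoxy groups, one of them twisted by the peri carbonyl.

Step 3
Reactants: 3 8-iodo-tri-O-methylgenistein; 4 ethoxyacetylene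
Product: 7 8-(ethoxyethynyl)-5,7-dimethoxy-3-(4-methoxyphenyl)chromen-4-one, via lithium ethoxyacetylide 5 (not isolated), via ethoxyethynylzinc chloride 6 (not isolated)
Conditions: 4, n-BuLi, THF, −78 °C; ZnCl2, −78 → 0 °C; then 3, Pd(PPh3)4 (5 mol %), THF, rt → 45 °C; pH 7 buffer work-up, basic Al2O3
Reagents that add atoms: none
Why: Negishi alkynylation, a known route to aryl alkoxyacetylenes: the C8–I bond adds oxidatively to zerovalent palladium, the rod-shaped and weakly basic zinc acetylide transmetalates without attacking the chromone, and the small sp nucleophile is little affected by the two ortho oxygen substituents.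

Step 4
Reactants: 7 8-(ethoxyethynyl)-tri-O-methylgenistein; 8 methyl coumalate (methyl 2-oxo-2H-pyran-5-carboxylate)
Product: 10 methyl 3-[5,7-dimethoxy-3-(4-methoxyphenyl)-4-oxochromen-8-yl]-4-ethoxybenzoate, via bridged bicyclic lactone 9 (not isolated)
Conditions: 8 (3 equiv, freshly sublimed, acid-free), 4 Å MS, toluene (1 M), 90 °C, sealed tube, Ar
Reagents that add atoms: none
Why: Inverse-electron-demand Diels–Alder reaction followed by cycloreversion: the electron-poor diene C3=C4–C5=C6 of 8 adds in a concerted but asynchronous [4+2] across the electron-rich triple bond of 7 to give lactone-bridged 9, which expels CO2 by retro-[4+2] at the bath temperature and aromatises irreversibly. The closest known reaction type is the benzannulation of coumalate esters with ynamines, alkoxyalkynes and ketene acetals, which delivers benzoates carrying the donor para to the ester. Ring B of D closes as a six-membered carbocycle by intermolecular cycloaddition (four carbons from 8, two from 7; new bonds D-C2'–C3' and D-C4'–C5'), not by cyclisation of a tethered chain. No stereocentre results, since both bridgeheads of 9 become sp2 on loss of CO2. The one selectivity required is orientation, and it is secured by polarity matching: the alkyne carbon bound to G-C8 is the nucleophilic β-carbon of the ynol ether and attacks pyrone C6, the terminus activated by both the C5 ester and the lactone carbonyl, so the ethoxy-bearing carbon joins C3 and ends para to CO2Me. Because only a linear sp carbon has to approach the diene, the three ortho substituents of the future axis do not block bond formation, and keeping the bath below about 100 °C holds back retro-ene loss of ethene from the ethyl ynol ether.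

Step 5
Reactants: 10 biaryl methyl ester
Product: 11 3-[5,7-dimethoxy-3-(4-methoxyphenyl)-4-oxochromen-8-yl]-4-ethoxybenzoic acid
Conditions: Me3SnOH (5 equiv), 1,2-dichloroethane, 80 °C; then 1 M HCl wash
Reagents that add atoms: trimethyltin hydroxide C[Sn](C)(C)O
Why: Neutral, tin-assisted acyl–oxygen ester hydrolysis is chosen because hydroxide would add to C2 of the fully alkylated isoflavone and open ring C, whereas this reagent should touch only the unhindered methyl benzoate.

Step 6
Reactants: 11 biaryl benzoic acid
Product: 13 8-[5-(2-diazoacetyl)-2-ethoxyphenyl]-5,7-dimethoxy-3-(4-methoxyphenyl)chromen-4-one, via acid chloride 12 (not isolated)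
Conditions: (COCl)2, DMF (cat.), CH2Cl2, 0 °C → rt, evaporate; Me3SiCHN2, Et3N, THF/MeCN, 0 °C → rt; aq. NaHCO3
Reagents that add atoms: (trimethylsilyl)diazomethane C[Si](C)(C)C=[N+]=[N-]
Why: First half of the Arndt–Eistert homologation: the aroyl chloride acylates the nucleophilic carbon of the diazoalkane, Et3N takes up HCl so that no chloromethyl ketone forms, the silyl group falls off on aqueous work-up, and no hydride or strong base ever meets the chromone enone.

Step 7
Reactants: 13 diazoketone
Product: 15 2-{3-[5,7-dimethoxy-3-(4-methoxyphenyl)-4-oxochromen-8-yl]-4-ethoxyphenyl}acetic acid, via aryl ketene 14 (not isolated)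
Conditions: AgO2CPh (0.2 equiv), Et3N, THF/H2O, rt → 45 °C, dark; then 1 M HCl
Reagents that add atoms: water O
Why: Silver-catalysed Wolff rearrangement: loss of N2 with 1,2-shift of the electron-rich aryl group gives the ketene, which water traps as the arylacetic acid, completing the one-carbon homologation under nearly neutral conditions.

Step 8
Reactants: 15 arylacetic acid; 16 resorcinol
Product: 18 8-[2-ethoxy-5-(7-hydroxy-4-oxochromen-3-yl)phenyl]-5,7-dimethoxy-3-(4-methoxyphenyl)chromen-4-one, via deoxybenzoin 17 (not isolated)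
Conditions: 16 (1.1 equiv), BF3·OEt2 (solvent), 85 °C; cool to 10 °C, DMF, then MeSO2Cl, 70 °C; ice-water
Reagents that add atoms: N,N-dimethylformamide CN(C)C=O
Why: Friedel–Crafts C-acylation of resorcinol at C4 by the BF3-activated acid gives the 2,4-dihydroxydeoxybenzoin, whose boron chelate is formylated at the activated methylene by the Vilsmeier–Haack-type iminium salt from DMF and MeSO2Cl and cyclises through the ortho hydroxyl with loss of dimethylamine, a standard one-pot isoflavone synthesis that tolerates the free para hydroxyl.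

Step 9
Reactants: 18 tetra-O-alkyl biisoflavone
Product: 19 5,7-dihydroxy-8-[2-hydroxy-5-(7-hydroxy-4-oxochromen-3-yl)phenyl]-3-(4-hydroxyphenyl)chromen-4-one (CNP0500144.0)
Conditions: BBr3 (12 equiv), CH2Cl2, −78 °C → rt; ice-water
Reagents that add atoms: none
Why: Lewis-acid ether cleavage: each aryl alkyl ether binds BBr3 and is dealkylated by bromide in SN2 fashion (methyl and ethyl alike), and the aprotic, low-temperature medium avoids the ring-opening and reclosure (Wessely–Moser isomerisation) that hot mineral acid could cause in an 8-aryl-5,7-dihydroxychromone.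

Compound list
1 | genistein | O=c1c(-c2ccc(O)cc2)coc2cc(O)cc(O)c12 | starting material
2 | 5,7-dimethoxy-3-(4-methoxyphenyl)chromen-4-one | O=c1c(-c2ccc(OC)cc2)coc2cc(OC)cc(OC)c12 | intermediate
3 | 8-iodo-5,7-dimethoxy-3-(4-methoxyphenyl)chromen-4-one | Ic1c(OC)cc(OC)c2c(=O)c(-c3ccc(OC)cc3)coc12 | intermediate
4 | ethoxyacetylene | C#COCC | starting material
5 | lithium ethoxyacetylide | CCOC#C[Li] | intermediate
6 | ethoxyethynylzinc chloride | CCOC#C[Zn]Cl | intermediate
7 | 8-(ethoxyethynyl)-5,7-dimethoxy-3-(4-methoxyphenyl)chromen-4-one | CCOC#Cc1c(OC)cc(OC)c2c(=O)c(-c3ccc(OC)cc3)coc12 | intermediate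
8 | methyl coumalate | COC(=O)c1ccc(=O)oc1 | starting material
9 | methyl 7-[5,7-dimethoxy-3-(4-methoxyphenyl)-4-oxochromen-8-yl]-8-ethoxy-3-oxo-2-oxabicyclo[2.2.2]octa-5,7-diene-6-carboxylate (racemic, one enantiomer drawn; bridgehead configuration fixed by the bicycle) | O=C1O[C@@H]2C(C(=O)OC)=C[C@H]1C(OCC)=C2c3c(OC)cc(OC)c4c(=O)c(-c5ccc(OC)cc5)coc34 | intermediate
10 | methyl 3-[5,7-dimethoxy-3-(4-methoxyphenyl)-4-oxochromen-8-yl]-4-ethoxybenzoate | CCOc1ccc(C(=O)OC)cc1-c1c(OC)cc(OC)c2c(=O)c(-c3ccc(OC)cc3)coc12 | intermediate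
11 | 3-[5,7-dimethoxy-3-(4-methoxyphenyl)-4-oxochromen-8-yl]-4-ethoxybenzoic acid | CCOc1ccc(C(=O)O)cc1-c1c(OC)cc(OC)c2c(=O)c(-c3ccc(OC)cc3)coc12 | intermediate
12 | 3-[5,7-dimethoxy-3-(4-methoxyphenyl)-4-oxochromen-8-yl]-4-ethoxybenzoyl chloride | CCOc1ccc(C(=O)Cl)cc1-c1c(OC)cc(OC)c2c(=O)c(-c3ccc(OC)cc3)coc12 | intermediate
13 | 8-[5-(2-diazoacetyl)-2-ethoxyphenyl]-5,7-dimethoxy-3-(4-methoxyphenyl)chromen-4-one | CCOc1ccc(C(=O)C=[N+]=[N-])cc1-c1c(OC)cc(OC)c2c(=O)c(-c3ccc(OC)cc3)coc12 | intermediate
14 | 8-[2-ethoxy-5-(2-oxoethenyl)phenyl]-5,7-dimethoxy-3-(4-methoxyphenyl)chromen-4-one (aryl ketene) | CCOc1ccc(C=C=O)cc1-c1c(OC)cc(OC)c2c(=O)c(-c3ccc(OC)cc3)coc12 | intermediate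
15 | 2-{3-[5,7-dimethoxy-3-(4-methoxyphenyl)-4-oxochromen-8-yl]-4-ethoxyphenyl}acetic acid | CCOc1ccc(CC(=O)O)cc1-c1c(OC)cc(OC)c2c(=O)c(-c3ccc(OC)cc3)coc12 | intermediate
16 | resorcinol | Oc1cccc(O)c1 | starting material
17 | 8-{5-[2-(2,4-dihydroxyphenyl)-2-oxoethyl]-2-ethoxyphenyl}-5,7-dimethoxy-3-(4-methoxyphenyl)chromen-4-one | CCOc1ccc(CC(=O)c2ccc(O)cc2O)cc1-c1c(OC)cc(OC)c2c(=O)c(-c3ccc(OC)cc3)coc12 | intermediate
18 | 8-[2-ethoxy-5-(7-hydroxy-4-oxochromen-3-yl)phenyl]-5,7-dimethoxy-3-(4-methoxyphenyl)chromen-4-one | CCOc1ccc(-c2coc3cc(O)ccc3c2=O)cc1-c1c(OC)cc(OC)c2c(=O)c(-c3ccc(OC)cc3)coc12 | intermediate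
19 | 5,7-dihydroxy-8-[2-hydroxy-5-(7-hydroxy-4-oxochromen-3-yl)phenyl]-3-(4-hydroxyphenyl)chromen-4-one | O=c1c(-c2ccc(O)c(-c3c(O)cc(O)c4c(=O)c(-c5ccc(O)cc5)coc34)c2)coc2cc(O)ccc12 | target

Total step count: 9. Longest linear sequence: 9 steps (1 → 19). Compounds 4, 8 and 16 enter as purchased materials.

Steps most likely to fail

Step 4. The cycloaddition may be too slow at the temperatures the ethyl ynol ether tolerates. Thermal retro-ene loss of ethene, or adventitious hydration of the triple bond, could then outrun ring formation. Shielding of the alkyne carbon next to G-C8 would add to the problem. The fallback sets out from iodide 3 and gives up the benzannulation in favour of a cross-coupling.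
- Commercial methyl 3-bromo-4-hydroxybenzoate is O-ethylated (EtI, K2CO3, DMF) to methyl 3-bromo-4-ethoxybenzoate F1.
- F1 is borylated (B2pin2, PdCl2(dppf), KOAc, dioxane, 90 °C) to methyl 4-ethoxy-3-(4,4,5,5-tetramethyl-1,3,2-dioxaborolan-2-yl)benzoate F2.
- F2 is joined to 3 by Suzuki–Miyaura coupling with a bulky biarylphosphine (Pd(OAc)2, SPhos, K3PO4, toluene/H2O, 90 °C).
- The route is rejoined at 10.

Step 3. Transmetalation and reductive elimination at the doubly ortho-oxygenated iodide may be sluggish. The zinc acetylide may homocouple, and the ynol ether may hydrate during aqueous work-up or chromatography. The fallback sets out from 3 and 4 and replaces the zinc reagent made in the flask by an isolable, neutral tin acetylide.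
- Lithium ethoxyacetylide 5 (from 4 and n-BuLi) is quenched with Bu3SnCl to give distillable tributyl(ethoxyethynyl)stannane F3.
- F3 is coupled with 3 under salt-free Stille conditions (PdCl2(PPh3)2, Et4NCl, DMF, 70 °C).
- The crude product is only filtered through basic Al2O3 before use.
- The route is rejoined at 7.

Step 8. C-acylation of resorcinol by the bulky, Lewis-basic acid may be incomplete. The peri 5-O-methyl group may be partly lost in hot BF3·OEt2, and the iminium reagent may over-react, together giving mixtures that are hard to purify. The fallback sets out from 15 and separates the three events.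
- Acid 15 acylates 1,3-dimethoxybenzene through its mixed trifluoroacetic anhydride ((CF3CO)2O, H3PO4 cat., rt). This gives 1-(2,4-dimethoxyphenyl)-2-{3-[5,7-dimethoxy-3-(4-methoxyphenyl)-4-oxochromen-8-yl]-4-ethoxyphenyl}ethanone F4.
- BBr3 in CH2Cl2 removes all six alkyl groups to give 1-(2,4-dihydroxyphenyl)-2-{3-[5,7-dihydroxy-3-(4-hydroxyphenyl)-4-oxochromen-8-yl]-4-hydroxyphenyl}ethanone F5.
- The phenol-tolerant BF3·OEt2/DMF/MeSO2Cl closure is carried out last on F5.
- The route is rejoined at the target 19.

Further compounds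
F1 | step 4 | methyl 3-bromo-4-ethoxybenzoate | CCOc1ccc(C(=O)OC)cc1Br
F2 | step 4 | methyl 4-ethoxy-3-(4,4,5,5-tetramethyl-1,3,2-dioxaborolan-2-yl)benzoate | CCOc1ccc(C(=O)OC)cc1B1OC(C)(C)C(C)(C)O1
F3 | step 3 | tributyl(ethoxyethynyl)stannane | CCOC#C[Sn](CCCC)(CCCC)CCCC
F4 | step 8 | 1-(2,4-dimethoxyphenyl)-2-{3-[5,7-dimethoxy-3-(4-methoxyphenyl)-4-oxochromen-8-yl]-4-ethoxyphenyl}ethanone | COc1ccc(C(=O)Cc2ccc(OCC)c(-c3c(OC)cc(OC)c4c(=O)c(-c5ccc(OC)cc5)coc34)c2)c(OC)c1
F5 | step 8 | 1-(2,4-dihydroxyphenyl)-2-{3-[5,7-dihydroxy-3-(4-hydroxyphenyl)-4-oxochromen-8-yl]-4-hydroxyphenyl}ethanone | Oc1ccc(C(=O)Cc2ccc(O)c(-c3c(O)cc(O)c4c(=O)c(-c5ccc(O)cc5)coc34)c2)c(O)c1
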